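**Assumption:** diplotrin A (2',5'-dihydroxy-3,7,8,4'-tetramethoxyflavone) has no stereocentres and is achiral, so the "single enantiomer" requirement needs no stereocontrol. The only stereo-element in the route is the chalcone E-alkene, which is consumed on cyclisation.

## Retrosynthetic overview

1. Target ⇒ 2',5'-di-O-benzyl ether; the hydroquinone B-ring is unmasked last by hydrogenolysis.
2. 3-OMe ⇒ 3-OH flavonol by O-methylation, done while the B-ring phenols are still benzylated.
3. Flavonol pyranone ring (the only ring formed) ⇒ 2'-hydroxychalcone by Algar–Flynn–Oyamada oxidative cyclisation.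
4. Chalcone ⇒ 2'-hydroxy-3',4'-dimethoxyacetophenone (A-ring) + 2,5-bis(benzyloxy)-4-methoxybenzaldehyde (B-ring) by Claisen–Schmidt condensation.
5. Aldehyde ⇒ methoxyhydroquinone by bis-benzylation, then Vilsmeier formylation para to OMe.

## Forward route

**Step 1**
Reactants: **1** methoxyhydroquinone (2-methoxybenzene-1,4-diol); **2** benzyl bromide
Product: **3** 1,4-bis(benzyloxy)-2-methoxybenzene
Conditions: BnBr (2.4 equiv), K2CO3, DMF, N2, rt → 60 °C
Reagents that add atoms: benzyl bromide, BrCc1ccccc1
Why: Williamson etherification of both phenols; degassed conditions prevent base/air oxidation of the hydroquinone to the quinone.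

**Step 2**
Reactants: **3** 1,4-bis(benzyloxy)-2-methoxybenzene; **4** N,N-dimethylformamide
Product: **5** 2,5-bis(benzyloxy)-4-methoxybenzaldehyde
Conditions: POCl3, DMF, 0 → 75 °C; then aq NaOAc
Reagents that add atoms: DMF, CN(C)C=O (formyl carbon); water, O (carbonyl oxygen on iminium hydrolysis)
Why: Vilsmeier–Haack formylation goes to the one unhindered position that is para to OMe and ortho to OBn, the same selectivity that turns 1,2,4-trimethoxybenzene into 2,4,5-trimethoxybenzaldehyde.

**Step 3**
Reactants: **5** 2,5-bis(benzyloxy)-4-methoxybenzaldehyde; **6** 1-(2-hydroxy-3,4-dimethoxyphenyl)ethanone (2'-hydroxy-3',4'-dimethoxyacetophenone)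
Product: **7** (E)-3-[2,5-bis(benzyloxy)-4-methoxyphenyl]-1-(2-hydroxy-3,4-dimethoxyphenyl)prop-2-en-1-one
Conditions: 50% aq KOH, EtOH/THF, rt, 24–48 h; then cold dilute HCl
Reagents that add atoms: none
Why: Claisen–Schmidt aldol condensation between a methyl ketone and a non-enolisable aldehyde; E1cB dehydration gives the conjugated E-enone.

**Step 4**
Reactants: **7** the chalcone; **8** hydrogen peroxide
Product: **9** 2-[2,5-bis(benzyloxy)-4-methoxyphenyl]-3-hydroxy-7,8-dimethoxy-4H-chromen-4-one
Conditions: 30% H2O2, aq NaOH, MeOH/THF, 0 °C → rt; acidify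
Reagents that add atoms: hydrogen peroxide, OO (the 3-OH oxygen)
Why: Algar–Flynn–Oyamada reaction; with no 6'-substituent on the A-ring the phenoxide cyclises 6-endo to the flavonol and not to the aurone, and benzyl and methyl ethers are inert to alkaline peroxide.

**Step 5**
Reactants: **9** the flavonol; **10** iodomethane
Product: **11** 2-[2,5-bis(benzyloxy)-4-methoxyphenyl]-3,7,8-trimethoxy-4H-chromen-4-one
Conditions: MeI, K2CO3, acetone, reflux
Reagents that add atoms: iodomethane, CI
Why: SN2 O-methylation of the acidic 3-OH, which is the only free hydroxyl in the molecule, so no selectivity problem arises.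

**Step 6**
Reactants: **11** the bis-benzyl 3-O-methylflavone
Product: **12** diplotrin A, 2-(2,5-dihydroxy-4-methoxyphenyl)-3,7,8-trimethoxy-4H-chromen-4-one
Conditions: H2 (1 atm), 10% Pd/C, EtOAc/MeOH, rt; filter and concentrate under Ar
Reagents that add atoms: none
Why: Catalytic hydrogenolysis cleaves both benzyl aryl ethers, while the aryl methyl ethers and the flavone enone are retained at 1 atm and rt when the reaction is stopped at H2 uptake.

## Compound list

1 | methoxyhydroquinone (2-methoxybenzene-1,4-diol) | COc1cc(O)ccc1O | starting material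
2 | benzyl bromide | BrCc1ccccc1 | starting material (reagent)
3 | 1,4-bis(benzyloxy)-2-methoxybenzene | COc1cc(OCc2ccccc2)ccc1OCc1ccccc1 | intermediate
4 | N,N-dimethylformamide | CN(C)C=O | starting material (reagent)
5 | 2,5-bis(benzyloxy)-4-methoxybenzaldehyde | COc1cc(OCc2ccccc2)c(C=O)cc1OCc1ccccc1 | intermediate
6 | 1-(2-hydroxy-3,4-dimethoxyphenyl)ethanone | CC(=O)c1ccc(OC)c(OC)c1O | starting material
7 | (E)-3-[2,5-bis(benzyloxy)-4-methoxyphenyl]-1-(2-hydroxy-3,4-dimethoxyphenyl)prop-2-en-1-one | COc1cc(OCc2ccccc2)c(/C=C/C(=O)c2ccc(OC)c(OC)c2O)cc1OCc1ccccc1 | intermediate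
8 | hydrogen peroxide | OO | starting material (reagent)
9 | 2-[2,5-bis(benzyloxy)-4-methoxyphenyl]-3-hydroxy-7,8-dimethoxy-4H-chromen-4-one | COc1cc(OCc2ccccc2)c(-c2oc3c(OC)c(OC)ccc3c(=O)c2O)cc1OCc1ccccc1 | intermediate
10 | iodomethane | CI | starting material (reagent)
11 | 2-[2,5-bis(benzyloxy)-4-methoxyphenyl]-3,7,8-trimethoxy-4H-chromen-4-one | COc1cc(OCc2ccccc2)c(-c2oc3c(OC)c(OC)ccc3c(=O)c2OC)cc1OCc1ccccc1 | intermediate
12 | diplotrin A, 2-(2,5-dihydroxy-4-methoxyphenyl)-3,7,8-trimethoxy-4H-chromen-4-one | COc1cc(O)c(-c2oc3c(OC)c(OC)ccc3c(=O)c2OC)cc1O | target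

## Summary

**Total steps:** 6
**Longest linear sequence:** 6 (1 → 3 → 5 → 7 → 9 → 11 → 12); acetophenone 6 is used as purchased.

**Steps most likely to fail, with fallbacks**

1. **Step 4 (AFO oxidation).** The ortho-benzyloxy B-ring may slow cyclisation or divert material to aurone or dihydroflavonol. Fallback: oxidise aldehyde 5 to the acid (Pinnick) and convert to the acid chloride, O-acylate 1-(2-hydroxy-3,4-dimethoxyphenyl)-2-methoxyethanone, then carry out Baker–Venkataraman rearrangement and acid cyclodehydration. This gives 3-methoxyflavone 11 directly and makes steps 4 and 5 unnecessary.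
2. **Step 2 (Vilsmeier formylation).** Risks are incomplete regiocontrol or partial benzyl ether cleavage by HCl/POCl3. Fallback: start from 2-hydroxy-4-methoxybenzaldehyde, introduce the 5-OH by Elbs persulfate oxidation (K2S2O8, aq NaOH) to 2,5-dihydroxy-4-methoxybenzaldehyde, then bis-benzylate to 5. The aldehyde is then present from the outset and no formylation is needed.
3. **Step 6 (hydrogenolysis).** Risks are over-reduction of the C2–C3 enone and air oxidation of the electron-rich hydroquinone to the quinone. Fallback: use MOM ethers in place of benzyl throughout, making the aldehyde by NBS bromination para to OMe, then Br/Li exchange and DMF quench. The final deprotection is then non-reductive (HCl/MeOH).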